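## The problem

The target, (3R,5S)-1-(4-hydroxy-3-methoxyphenyl)octane-3,5-diyl diacetate 15, is an open eight-carbon chain, numbered here from the benzylic carbon C1 to the methyl carbon C8. It carries a guaiacol ring on C1, acetoxy groups on C3 and C5 and a propyl terminus; the only ring is the arene, which can be bought. The work is therefore a linear chain assembly that places two oxygen-bearing stereocentres in a syn 1,3-relationship with the correct absolute sense. Because C3 and C5 are 1,3-related, either could direct the other through a six-membered acetal or chelate, but that still needs one asymmetric and one diastereoselective step; a building block holding both centres removes the question. Three elements are fragile. The secondary acetates do not survive base or nucleophiles and must come late. The phenol would be acetylated with the alcohols unless it stays masked until after acetylation and is then freed under neutral conditions. The electron-rich arene is easily oxidised and must be absent from any oxidative bond formation. The enabling feature is that C2–C6, with syn oxygens on C3 and C5, is atom for atom the chain of the commercial statin side-chain acetonide 1, a cis-4,6-disubstituted 2,2-dimethyl-1,3-dioxane whose hydroxymethyl carbon is C2 and whose acetate methylene is C6. The ester carbon of 1 hangs on C6 exactly where C7 must be attached, so an anodic decarboxylation joining the C6 radical to the ethyl radical of propanoic acid 5 completes the propyl terminus without touching either stereocentre.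

## Retrosynthesis

**15 back to 12 (O–benzyl, O–acetyl and ketal C–O bonds; no skeletal bond).** Phenol 15 is traced to its benzyl ether 14, since hydrogenolysis is the one unmasking that is neutral enough for two secondary acetates. 14 is the diacetate of diol 13, and 13 is the hydrolysis product of acetonide 12. Freeing the phenol earlier would make the acetylation ambiguous; in this order the only hydroxyls present when 13 is acylated are those on C3 and C5. The precursor 12 is simpler in that its diol is locked in a ketal that tolerates organometallic reagents. The forward steps must leave the C3–O and C5–O bonds intact, which hydrolysis, acylation and hydrogenolysis all do.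

**12 to 8 and 11 (C1–C2).** Cutting C1–C2 gives primary triflate 8, with C2 as electrophile, and benzylic Grignard reagent 11, which brings C1 and the arene. The neighbouring cuts are worse: C2–C3 would break into a stereocentre, and the aryl–C1 bond would need a two-carbon organometallic beta to a ketal oxygen, which is prone to elimination. Both pieces are much simpler: 8 is a seven-carbon chiral fragment without arene, and 11 comes in two steps from benzyl alcohol 9 through chloride 10. The forward reaction is a substitution at a primary carbon slowed by the adjacent ring oxygen, hence the triflate leaving group and copper catalysis. C2 is a methylene, so no stereochemistry is at stake.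

**8 to 6 (O–S and O–Si bonds).** Triflate 8 comes from alcohol 7, and 7 from silyl ether 6. The silyl group is carried through the electrolysis for three reasons. It prevents acid-promoted migration of the ketal onto the terminal oxygen, it keeps the coupling product non-volatile and easy to separate, and a triisopropylsilyl group brings no arene to the anode. The forward steps are a fluoride desilylation and a sulfonylation.

**6 to 4 and 5 (C6–C7, the key cut).** Cutting C6–C7 leads to carboxylic acid 4 and propanoic acid 5, each of which gives up its carboxyl carbon. The alternative cut at C7–C8 would keep the carboxyl carbon but require reduction, activation and a methyl nucleophile, three operations instead of one. A cut at C5–C6 would recreate a stereocentre that is already present. The precursor 4 is the purchased chiral building block with one protecting group. The forward reaction must favour heterocoupling over self-coupling of 4, keep the C6 radical from being oxidised to a cation, and meet nothing else that is oxidisable. This is why the arene is introduced only afterwards.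

**4 to 1 (acyl–O and O–Si bonds).** Acid 4 arises through its sodium salt 3 by saponification of tert-butyl ester 2, and 2 by silylation of commercial alcohol 1. The silyl ether must tolerate hot hydroxide, which decides for triisopropylsilyl over silyl groups that are more base-labile.

## Roads not taken

**Alternative 1:** Lactol A1, (4R,6R)-6-[2-(4-hydroxy-3-methoxyphenyl)ethyl]oxane-2,4-diol, would come from cutting C3–C4 and C5–C6. A deoxyribose-phosphate aldolase would add acetaldehyde A3 twice to 3-(4-hydroxy-3-methoxyphenyl)propanal A2, and the 3,5-dihydroxy aldehyde would close to A1 between the C3 oxygen and C7.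
- Merits: both stereocentres come from the catalyst, from achiral inputs, in water, in one operation and without protecting groups. The sense of induction is the one needed.
- Weak points: A2 is a lipophilic arylpropanal without a polar alpha substituent, a demanding acceptor for this enzyme class, and A3 at preparative concentration tends to inactivate the enzyme. The anomeric carbon of A1 is C7, one carbon short and at the wrong oxidation level, so a Wittig methylenation of the lactol and a hydrogenation must follow. The free phenol of A1 would be acetylated with the alcohols, which calls for a selective aryl-acetate cleavage or a protected, even less enzyme-friendly acceptor.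
- Comparison: if the enzymatic step worked on A2 this road would be clearly shorter and more elegant in the origin of its chirality. The chosen plan sets against this that the same syn pattern is bought ready-made in 1, that the carbon count fits exactly, and that each step rests on broad precedent.

**Alternative 2:** Diacetate A4, (3R,5S)-1-(4-benzyloxy-3-methoxyphenyl)octane-3,5-diyl diacetate, is the same structure as 14 and would come from cutting C2–C3. NiBr2(dme) with a chiral bis(oxazoline) ligand would couple both C1 epimers of (3S)-1-bromohexane-1,3-diyl diacetate A5 with [2-(4-benzyloxy-3-methoxyphenyl)ethyl]zinc bromide A6, fixing the C3 configuration.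
- Merits: it is the most convergent plan, reaches the penultimate compound in one bond formation, needs no ketal or silyl group and brings the arene in late.
- Weak points: A5 is an alpha-bromoalkyl ester, hydrolytically fragile, and its C5 stereocentre still needs an asymmetric step of its own. The two epimers of A5 are diastereomers, not enantiomers, so the catalyst must impose the configuration at C3 with or against the bias of the existing acetate, and the neighbouring acetoxy group may coordinate nickel. Any anti isomer would be an oily diastereomer that is hard to remove.
- Comparison: this road is better in convergence and in longest linear sequence. The chosen plan offers configurational certainty in return: both centres are purchased with fixed relative and absolute configuration, and no step has to be diastereoselective.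

**Alternative 3:** Acetal A7, (4R,6R)-2,4,6-cis-6-[2-(4-benzyloxy-3-methoxyphenyl)ethyl]-2-phenyl-4-[(E)-prop-1-enyl]-1,3-dioxane, would come from forming the C5–O bond by allylic transposition. Re2O7 would move the C7 hydroxyl of (3R,5E)-1-(4-benzyloxy-3-methoxyphenyl)oct-5-ene-3,7-diol A8 to C5, and benzaldehyde dimethyl acetal A9 would trap the C3 and C5 oxygens as the all-equatorial benzylidene acetal.
- Merits: the step is stereoconvergent, since the C7 configuration of A8 is irrelevant. C5 is set under thermodynamic control by C3, so only one stereocentre needs an asymmetric reagent.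
- Weak points: A8 has to be built first, by an asymmetric allylation and a chain extension, which costs about what the transposition saves. The propenyl group of A7 must be hydrogenated while the C5–O bond is allylic, with a risk of hydrogenolysis. Palladium would also remove the benzylidene and benzyl groups together and expose the phenol before acetylation. The ionising conditions could also let the electron-rich arene capture the C5 cation.
- Comparison: this road is of similar length and more economical in stereochemical information. The chosen plan has a saturated chain from the start, no allylic C–O bond at any hydrogenation and no equilibrium to rely on.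

Key step: step 3

Remark: the chain numbering C1–C8 of the target is used for all intermediates, and benzyl alcohol 9 is taken as a catalogue compound.

## Route

Step 1
Reactants: 1 tert-butyl 2-[(4R,6S)-6-(hydroxymethyl)-2,2-dimethyl-1,3-dioxan-4-yl]acetate
Product: 2 tert-butyl 2-[(4R,6S)-2,2-dimethyl-6-(triisopropylsilyloxymethyl)-1,3-dioxan-4-yl]acetate
Conditions: i-Pr3SiCl, imidazole, DMF, rt
Reagents that add atoms: chlorotri(propan-2-yl)silane, CC(C)[Si](Cl)(C(C)C)C(C)C
Why: Standard silylation of an unhindered primary alcohol; the triisopropylsilyl ether is chosen because it survives the hydroxide hydrolysis of step 2, brings no arene to the anode, blocks ketal migration onto the terminal oxygen and makes the coupling product non-volatile.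

Step 2
Reactants: 2 tert-butyl 2-[(4R,6S)-2,2-dimethyl-6-(triisopropylsilyloxymethyl)-1,3-dioxan-4-yl]acetate
Product: 4 2-[(4R,6S)-2,2-dimethyl-6-(triisopropylsilyloxymethyl)-1,3-dioxan-4-yl]acetic acid, via sodium carboxylate 3 (not isolated)
Conditions: NaOH, MeOH/THF/H2O, 55 °C; then 1 M HCl to pH 4, 0 °C
Reagents that add atoms: sodium hydroxide, [Na+].[OH-]
Why: Saponification by acyl–oxygen cleavage of a tert-butyl ester that is hindered but activated by its beta-oxygen; ketal and silyl ether tolerate hot hydroxide, and cold, brief acidification frees the acid without opening the acetonide or touching a stereocentre.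

Step 3
Reactants: 4 2-[(4R,6S)-2,2-dimethyl-6-(triisopropylsilyloxymethyl)-1,3-dioxan-4-yl]acetic acid; 5 propanoic acid
Product: 6 triisopropyl{[(4S,6S)-2,2-dimethyl-6-propyl-1,3-dioxan-4-yl]methoxy}silane
Conditions: Pt foil anode, Pt cathode, undivided cell, 5 (10 equiv), NaOMe (ca. 5% neutralisation), MeOH, ca. 0.25 A cm−2, 15–20 °C
Reagents that add atoms: none
Why: Mixed Kolbe electrolysis: both carboxylates are adsorbed on the platinum anode, lose one electron and then CO2, so the primary C6 radical from 4 and the ethyl radical from 5 are generated side by side in a dense layer at the electrode and combine to form C6–C7. The closest known reaction type is the crossed Kolbe coupling of beta-alkoxy carboxylic acids, ketal-protected hydroxy acids among them, with a cheap alkanoic co-acid. No ring is closed and no stereocentre is created; C5 is next to the radical carbon but never becomes a radical centre, and beta-scission of its C–O bond is too slow to compete, so both purchased centres are retained. The step needs heterocoupling to beat self-coupling of 4, which the tenfold excess of 5 should secure on statistical grounds, while the by-products from 5 alone (butane, ethane, ethene, ethyl propanoate) are volatile. It also needs the radical pathway to beat further oxidation to a carbocation (Hofer–Moest products); the electron-withdrawing beta-oxygen, smooth platinum, high current density and a weakly acidic, only partly neutralised electrolyte all favour the radical. Nothing else is oxidisable: the silyl ether and ketal are inert, the solvent is shielded by the carboxylate layer, and the electron-rich arene has not yet been introduced. The ketal is safe because a carboxylic acid buffered by its own salt in methanol is far too weak an acid to open it.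

Step 4
Reactants: 6 triisopropyl{[(4S,6S)-2,2-dimethyl-6-propyl-1,3-dioxan-4-yl]methoxy}silane
Product: 7 [(4S,6S)-2,2-dimethyl-6-propyl-1,3-dioxan-4-yl]methanol
Conditions: Bu4NF, THF, rt
Reagents that add atoms: none
Why: Fluoride-induced desilylation driven by the strong Si–F bond; the ketal is inert to fluoride and to the mildly basic medium.

Step 5
Reactants: 7 [(4S,6S)-2,2-dimethyl-6-propyl-1,3-dioxan-4-yl]methanol
Product: 8 [(4S,6S)-2,2-dimethyl-6-propyl-1,3-dioxan-4-yl]methyl trifluoromethanesulfonate
Conditions: Tf2O, pyridine, CH2Cl2, −20 °C; used crude at once
Reagents that add atoms: trifluoromethanesulfonic anhydride, O=S(=O)(OS(=O)(=O)C(F)(F)F)C(F)(F)F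
Why: O-sulfonylation of a primary alcohol with triflic anhydride; the C–O bond of the carbinol is not broken and the adjacent stereocentre is untouched, and cold handling keeps the reactive triflate intact.

Step 6
Reactants: 9 (4-benzyloxy-3-methoxyphenyl)methanol
Product: 10 1-benzyloxy-4-(chloromethyl)-2-methoxybenzene
Conditions: SOCl2, cat. DMF, CH2Cl2, 0 °C to rt
Reagents that add atoms: thionyl chloride, ClS(Cl)=O
Why: Chlorodehydroxylation of an electron-rich benzylic alcohol with thionyl chloride through the chlorosulfite; the benzyl aryl ether tolerates the HCl released at this temperature.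

Step 7
Reactants: 10 1-benzyloxy-4-(chloromethyl)-2-methoxybenzene
Product: 11 (4-benzyloxy-3-methoxybenzyl)magnesium chloride (titrated THF solution, used directly)
Conditions: Mg turnings (excess, activated), THF, 0 °C, slow addition at high dilution
Reagents that add atoms: magnesium, [Mg]
Why: Grignard formation by insertion of magnesium into the benzylic C–Cl bond; slow addition of a dilute chloride solution onto excess metal at low temperature suppresses Wurtz coupling.

Step 8
Reactants: 8 [(4S,6S)-2,2-dimethyl-6-propyl-1,3-dioxan-4-yl]methyl trifluoromethanesulfonate; 11 (4-benzyloxy-3-methoxybenzyl)magnesium chloride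
Product: 12 (4R,6S)-4-[2-(4-benzyloxy-3-methoxyphenyl)ethyl]-2,2-dimethyl-6-propyl-1,3-dioxane
Conditions: CuBr·SMe2 (10 mol %), THF/Et2O, −40 to 0 °C
Reagents that add atoms: none
Why: Copper-catalysed alkylation of a Grignard reagent with a primary alkyl triflate (SN2 displacement by a benzylcopper species formed with monovalent copper); it forms C1–C2 at a non-stereogenic methylene, and the triflate is reactive enough to overcome the retarding beta-oxygen at temperatures where the ketal is inert.

Step 9
Reactants: 12 (4R,6S)-4-[2-(4-benzyloxy-3-methoxyphenyl)ethyl]-2,2-dimethyl-6-propyl-1,3-dioxane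
Product: 13 (3R,5S)-1-(4-benzyloxy-3-methoxyphenyl)octane-3,5-diol
Conditions: 1 M aq HCl, THF, rt
Reagents that add atoms: none
Why: Acid-catalysed hydrolysis of the isopropylidene ketal; the C3–O and C5–O bonds are not broken, so the syn configuration is kept, and the benzyl ether is stable to dilute acid.

Step 10
Reactants: 13 (3R,5S)-1-(4-benzyloxy-3-methoxyphenyl)octane-3,5-diol
Product: 14 (3R,5S)-1-(4-benzyloxy-3-methoxyphenyl)octane-3,5-diyl diacetate
Conditions: Ac2O, pyridine, cat. DMAP, CH2Cl2, rt
Reagents that add atoms: acetic anhydride, CC(=O)OC(C)=O
Why: DMAP-catalysed acylation of both secondary alcohols; the phenol is still a benzyl ether, so only the two required acetates can form.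

Step 11
Reactants: 14 (3R,5S)-1-(4-benzyloxy-3-methoxyphenyl)octane-3,5-diyl diacetate
Product: 15 (3R,5S)-1-(4-hydroxy-3-methoxyphenyl)octane-3,5-diyl diacetate
Conditions: H2 (1 atm), Pd/C, EtOAc, rt
Reagents that add atoms: none
Why: Hydrogenolysis of the benzyl aryl ether over palladium under neutral conditions; the secondary acetates are neither benzylic nor allylic and should be neither reduced nor migrated.

## Compound list

1 | tert-butyl 2-[(4R,6S)-6-(hydroxymethyl)-2,2-dimethyl-1,3-dioxan-4-yl]acetate | CC(C)(C)OC(=O)C[C@@H](C[C@@H](CO)O1)OC1(C)C | starting material
2 | tert-butyl 2-[(4R,6S)-2,2-dimethyl-6-(triisopropylsilyloxymethyl)-1,3-dioxan-4-yl]acetate | CC(C)(C)OC(=O)C[C@@H](C[C@@H](CO[Si](C(C)C)(C(C)C)C(C)C)O1)OC1(C)C | intermediate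
3 | sodium 2-[(4R,6S)-2,2-dimethyl-6-(triisopropylsilyloxymethyl)-1,3-dioxan-4-yl]acetate | [Na+].[O-]C(=O)C[C@@H](C[C@@H](CO[Si](C(C)C)(C(C)C)C(C)C)O1)OC1(C)C | intermediate
4 | 2-[(4R,6S)-2,2-dimethyl-6-(triisopropylsilyloxymethyl)-1,3-dioxan-4-yl]acetic acid | OC(=O)C[C@@H](C[C@@H](CO[Si](C(C)C)(C(C)C)C(C)C)O1)OC1(C)C | intermediate
5 | propanoic acid | CCC(=O)O | starting material
6 | triisopropyl{[(4S,6S)-2,2-dimethyl-6-propyl-1,3-dioxan-4-yl]methoxy}silane | CCC[C@@H](C[C@@H](CO[Si](C(C)C)(C(C)C)C(C)C)O1)OC1(C)C | intermediate
7 | [(4S,6S)-2,2-dimethyl-6-propyl-1,3-dioxan-4-yl]methanol | CCC[C@@H](C[C@@H](CO)O1)OC1(C)C | intermediate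
8 | [(4S,6S)-2,2-dimethyl-6-propyl-1,3-dioxan-4-yl]methyl trifluoromethanesulfonate | CCC[C@@H](C[C@@H](COS(=O)(=O)C(F)(F)F)O1)OC1(C)C | intermediate
9 | (4-benzyloxy-3-methoxyphenyl)methanol | COc1cc(CO)ccc1OCc1ccccc1 | starting material
10 | 1-benzyloxy-4-(chloromethyl)-2-methoxybenzene | COc1cc(CCl)ccc1OCc1ccccc1 | intermediate
11 | (4-benzyloxy-3-methoxybenzyl)magnesium chloride | COc1cc(C[Mg]Cl)ccc1OCc1ccccc1 | intermediate
12 | (4R,6S)-4-[2-(4-benzyloxy-3-methoxyphenyl)ethyl]-2,2-dimethyl-6-propyl-1,3-dioxane | CCC[C@@H](C[C@@H](CCc2ccc(OCc3ccccc3)c(OC)c2)O1)OC1(C)C | intermediate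
13 | (3R,5S)-1-(4-benzyloxy-3-methoxyphenyl)octane-3,5-diol | CCC[C@@H](C[C@@H](CCc1ccc(OCc2ccccc2)c(OC)c1)O)O | intermediate
14 | (3R,5S)-1-(4-benzyloxy-3-methoxyphenyl)octane-3,5-diyl diacetate | CCC[C@@H](C[C@@H](CCc1ccc(OCc2ccccc2)c(OC)c1)OC(C)=O)OC(C)=O | intermediate
15 | (3R,5S)-1-(4-hydroxy-3-methoxyphenyl)octane-3,5-diyl diacetate | CCC[C@@H](C[C@@H](CCc1ccc(O)c(OC)c1)OC(C)=O)OC(C)=O | target

## Step count and risk

Total step count: 11. Longest linear sequence: 9 steps from acetonide 1 (steps 1, 2, 3, 4, 5, 8, 9, 10, 11); the arene branch contributes steps 6 and 7.

**Step 3 (key step).** The likeliest failure is diversion of the C6 radical before it meets an ethyl radical: further oxidation to the cation with solvent capture, disproportionation, self-coupling, or fouling of the anode. Fallback, which makes C7–C8 in place of C6–C7: setting out from ester 2, reduction with LiAlH4 (THF, 0 °C) would give 2-[(4S,6S)-2,2-dimethyl-6-(triisopropylsilyloxymethyl)-1,3-dioxan-4-yl]ethanol F1. TsCl in pyridine would convert it into 2-[(4S,6S)-2,2-dimethyl-6-(triisopropylsilyloxymethyl)-1,3-dioxan-4-yl]ethyl 4-methylbenzenesulfonate F2. Displacement with Me2CuLi (Et2O, −20 to 0 °C) keeps the former carboxyl carbon as C7, adds C8 as a methyl nucleophile and rejoins the route at 6.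

**Step 2.** The likeliest failure is slow hydrolysis of the hindered tert-butyl ester. That leaves time for enolate-driven beta-elimination that opens the dioxane, or the ketal may be lost during acidification. Fallback, a redox detour instead of hydrolysis: from 2, i-Bu2AlH (CH2Cl2, −78 °C) would stop at 2-[(4R,6S)-2,2-dimethyl-6-(triisopropylsilyloxymethyl)-1,3-dioxan-4-yl]acetaldehyde F3. Buffered Pinnick oxidation (NaClO2, NaH2PO4, 2-methylbut-2-ene, t-BuOH/H2O) would then deliver the acid, rejoining the route at 4.

**Step 7.** The likeliest failure is Wurtz-type homocoupling of the electron-rich benzylic chloride at the metal surface, which consumes the halide before the reagent accumulates. Fallback, a sulfone-stabilised benzylic carbanion in place of the organomagnesium: from 10, PhSO2Na in DMF would give 1-benzyloxy-2-methoxy-4-[(phenylsulfonyl)methyl]benzene F4. Deprotonation with n-BuLi (THF, −78 °C) and alkylation with triflate 8 would give (4S,6S)-4-[2-(4-benzyloxy-3-methoxyphenyl)-2-(phenylsulfonyl)ethyl]-2,2-dimethyl-6-propyl-1,3-dioxane F5, as a mixture of epimers at the sulfonyl carbon. Reductive desulfonylation with Mg in MeOH rejoins the route at 12.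

**Step 8.** The likeliest failure is that substitution at the methylene next to the ring oxygen is too slow, so that the triflate is consumed by attack at sulfur or by ionisation assisted by the ring oxygens. Fallback, olefination instead of substitution: from alcohol 7, Swern oxidation would give (4S,6S)-2,2-dimethyl-6-propyl-1,3-dioxane-4-carbaldehyde F6. Chloride 10 and PPh3 would give [(4-benzyloxy-3-methoxyphenyl)methyl]triphenylphosphonium chloride F7. A Wittig reaction (NaN(SiMe3)2, THF) would give (4S,6S)-4-[2-(4-benzyloxy-3-methoxyphenyl)ethenyl]-2,2-dimethyl-6-propyl-1,3-dioxane F8 as an E/Z mixture. Diimide (TsNHNH2, NaOAc, aqueous DME, reflux) would saturate the double bond without touching the benzyl ether, rejoining the route at 12.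

## Further compounds

F1 | step 3 | 2-[(4S,6S)-2,2-dimethyl-6-(triisopropylsilyloxymethyl)-1,3-dioxan-4-yl]ethanol | OCC[C@@H](C[C@@H](CO[Si](C(C)C)(C(C)C)C(C)C)O1)OC1(C)C
F2 | step 3 | 2-[(4S,6S)-2,2-dimethyl-6-(triisopropylsilyloxymethyl)-1,3-dioxan-4-yl]ethyl 4-methylbenzenesulfonate | Cc1ccc(cc1)S(=O)(=O)OCC[C@@H](C[C@@H](CO[Si](C(C)C)(C(C)C)C(C)C)O1)OC1(C)C
F3 | step 2 | 2-[(4R,6S)-2,2-dimethyl-6-(triisopropylsilyloxymethyl)-1,3-dioxan-4-yl]acetaldehyde | O=CC[C@@H](C[C@@H](CO[Si](C(C)C)(C(C)C)C(C)C)O1)OC1(C)C
F4 | step 7 | 1-benzyloxy-2-methoxy-4-[(phenylsulfonyl)methyl]benzene | COc1cc(CS(=O)(=O)c2ccccc2)ccc1OCc1ccccc1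
F5 | step 7 | (4S,6S)-4-[2-(4-benzyloxy-3-methoxyphenyl)-2-(phenylsulfonyl)ethyl]-2,2-dimethyl-6-propyl-1,3-dioxane (epimers at the sulfonyl carbon) | CCC[C@@H](C[C@@H](CC(c2ccc(OCc3ccccc3)c(OC)c2)S(=O)(=O)c2ccccc2)O1)OC1(C)C
F6 | step 8 | (4S,6S)-2,2-dimethyl-6-propyl-1,3-dioxane-4-carbaldehyde | CCC[C@@H](C[C@@H](C=O)O1)OC1(C)C
F7 | step 8 | [(4-benzyloxy-3-methoxyphenyl)methyl]triphenylphosphonium chloride | COc1cc(C[P+](c2ccccc2)(c2ccccc2)c2ccccc2)ccc1OCc1ccccc1.[Cl-]
F8 | step 8 | (4S,6S)-4-[2-(4-benzyloxy-3-methoxyphenyl)ethenyl]-2,2-dimethyl-6-propyl-1,3-dioxane (E/Z mixture) | CCC[C@@H](C[C@@H](C=Cc2ccc(OCc3ccccc3)c(OC)c2)O1)OC1(C)C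
A1 | alternative 1 | (4R,6R)-6-[2-(4-hydroxy-3-methoxyphenyl)ethyl]oxane-2,4-diol (anomeric mixture) | OC1C[C@@H](C[C@@H](CCc2ccc(O)c(OC)c2)O1)O
A2 | alternative 1 | 3-(4-hydroxy-3-methoxyphenyl)propanal | COc1cc(CCC=O)ccc1O
A3 | alternative 1 | acetaldehyde | CC=O
A4 | alternative 2 | (3R,5S)-1-(4-benzyloxy-3-methoxyphenyl)octane-3,5-diyl diacetate | CCC[C@@H](C[C@@H](CCc1ccc(OCc2ccccc2)c(OC)c1)OC(C)=O)OC(C)=O
A5 | alternative 2 | (3S)-1-bromohexane-1,3-diyl diacetate (both C1 epimers) | CCC[C@@H](CC(Br)OC(C)=O)OC(C)=O
A6 | alternative 2 | [2-(4-benzyloxy-3-methoxyphenyl)ethyl]zinc bromide | COc1cc(CC[Zn]Br)ccc1OCc1ccccc1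
A7 | alternative 3 | (4R,6R)-2,4,6-cis-6-[2-(4-benzyloxy-3-methoxyphenyl)ethyl]-2-phenyl-4-[(E)-prop-1-enyl]-1,3-dioxane | C/C=C/[C@@H](C[C@@H](CCc2ccc(OCc3ccccc3)c(OC)c2)O1)O[C@@H]1c4ccccc4
A8 | alternative 3 | (3R,5E)-1-(4-benzyloxy-3-methoxyphenyl)oct-5-ene-3,7-diol (either C7 epimer) | CC(O)/C=C/C[C@@H](CCc1ccc(OCc2ccccc2)c(OC)c1)O
A9 | alternative 3 | benzaldehyde dimethyl acetal | COC(OC)c1ccccc1
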